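Numbering: ten-membered ring C1 (ketone), C2, C3 (enol ether carbon), C4 (methyl C15), C5, C6 (lactone O), C7, C8 (ester O), C9, C10 (methyl C14, ring O); lactone carbons C11 (methyl C13) and C12. Enabling feature: C7 is the β-carbon of the C6–O–C12 butenolide ring and its neighbour C8 is oxygenated, so an acyl radical at C8 is polarity-matched to the C7=C11 bond, and the furanone ring already ties C3 to C10 through oxygen.
Retrosynthesis cuts, in order: the C8–O tiglate ester; C7–C8 (ten-membered ring); the butenolide at C7=C11 and O–C12; the furanone at O–C3 and C1–C2. This leaves an N-methoxy-N-methylamide (C8–C10, C1, C14) and an alkyne (C2–C7, C15).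
Forward: the two fragments are joined at C1–C2; the furanone ring closes first, the butenolide ring second, the ten-membered ring third; reduction and esterification at C8 finish the synthesis.
Stereochemistry: C10 from (S)-lactic acid (alkylation of its pivalaldehyde acetal with retention); C6 from (R)-5-(hydroxymethyl)butyrolactone; C4 by trans-methylation of that lactone; C7 by anti radical addition to the butenolide; C11 by base equilibration; C8 by hydride reduction, then Mitsunobu inversion.

Key step: step 16

Assumption: hydride is taken to attack the C8 carbonyl of the all-trans tricyclic ketone from the face that carries H7 (away from the C7–C11 bond and the C10 methyl), so the alcohol is 8R and the ester is formed with inversion.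

Step 1
Reactants: 1 (S)-lactic acid; 2 pivalaldehyde
Product: 3 (2S,5S)-2-tert-butyl-5-methyl-1,3-dioxolan-4-one
Conditions: p-toluenesulfonic acid monohydrate (cat.), H2SO4 (cat.), pentane, reflux with water separator; crystallisation at −78 °C
Reagents that add atoms: none
Why: Acid-catalysed acetalisation with azeotropic removal of water should give the cis acetal, in which the lactic acid centre fixes the configuration of the new acetal carbon (self-regeneration of a stereocentre).

Step 2
Reactants: 3; 4 tert-butyl bromoacetate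
Product: 6 tert-butyl 2-[(2S,4R)-2-tert-butyl-4-methyl-5-oxo-1,3-dioxolan-4-yl]acetate, via lithium enolate 5 (not isolated)
Conditions: LiN(i-Pr)2, THF, −78 °C; then 4, −78 to −40 °C
Reagents that add atoms: none
Why: Enolate alkylation in which the bromide approaches the planar enolate anti to the tert-butyl group of the acetal, so the quaternary centre (later C10) forms with net retention of the lactic acid configuration.

Step 3
Reactants: 6
Product: 7 tert-butyl (3R)-3-hydroxy-4-[methoxy(methyl)amino]-3-methyl-4-oxobutanoate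
Conditions: MeNHOMe·HCl, i-PrMgCl, THF, −20 °C to rt
Reagents that add atoms: N,O-dimethylhydroxylamine hydrochloride, CNOC.Cl
Why: Aminolysis of the activated acetal ester by the magnesium amide, after which the hemiacetal collapses with loss of pivalaldehyde while the hindered tert-butyl ester should stay intact.

Step 4
Reactants: 7
Product: 8 tert-butyl (3R)-4-[methoxy(methyl)amino]-3-methyl-4-oxo-3-[(trimethylsilyl)oxy]butanoate
Conditions: Me3SiCl, imidazole, DMF, rt
Reagents that add atoms: chlorotrimethylsilane, C[Si](C)(C)Cl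
Why: Silylation of the tertiary alcohol, so that no alkoxide β to the ester (retro-aldol risk) is present during the acetylide addition.

Step 5
Reactants: 9 (5R)-5-(hydroxymethyl)dihydrofuran-2(3H)-one
Product: 10 (5R)-5-[(trityloxy)methyl]dihydrofuran-2(3H)-one
Conditions: Ph3CCl, Et3N, 4-(dimethylamino)pyridine (cat.), CH2Cl2, rt
Reagents that add atoms: trityl chloride, ClC(c1ccccc1)(c1ccccc1)c1ccccc1
Why: Tritylation of the primary alcohol gives a bulky ether that shields one face of the lactone enolate in the next step.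

Step 6
Reactants: 10
Product: 12 (3S,5R)-3-methyl-5-[(trityloxy)methyl]dihydrofuran-2(3H)-one, via lithium enolate 11 (not isolated)
Conditions: LiN(i-Pr)2, THF, −78 °C; then MeI, −78 °C
Reagents that add atoms: iodomethane, CI
Why: Lactone enolate alkylation in which iodomethane enters anti to the trityloxymethyl group, giving the trans lactone and with it the C4 methyl centre of the target.

Step 7
Reactants: 12
Product: 13 (3S,5R)-3-methyl-5-[(trityloxy)methyl]tetrahydrofuran-2-ol (mixture of anomers)
Conditions: i-Bu2AlH, CH2Cl2, −78 °C; aqueous potassium sodium tartrate work-up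
Reagents that add atoms: none
Why: Partial reduction of the lactone, which stops at the lactol because the aluminium hemiacetal is stable at −78 °C.

Step 8
Reactants: 13
Product: 14 (2R,4S)-4-methyl-1-(trityloxy)hex-5-yn-2-ol
Conditions: dimethyl (1-diazo-2-oxopropyl)phosphonate, K2CO3, MeOH, 0 °C to rt
Reagents that add atoms: dimethyl (1-diazo-2-oxopropyl)phosphonate, COP(=O)(OC)C(=[N+]=[N-])C(C)=O
Why: Seyferth–Gilbert homologation with the Ohira–Bestmann reagent acts on the hydroxy aldehyde in equilibrium with the lactol and adds C2, and the mild carbonate conditions should leave the α-methyl centre intact.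

Step 9
Reactants: 14
Product: 15 tert-butyl(dimethyl){[(2R,4S)-4-methyl-1-(trityloxy)hex-5-yn-2-yl]oxy}silane
Conditions: t-BuMe2SiOTf, 2,6-lutidine, CH2Cl2, −78 °C
Reagents that add atoms: tert-butyldimethylsilyl trifluoromethanesulfonate, CC(C)(C)[Si](C)(C)OS(=O)(=O)C(F)(F)F
Why: Silylation of the secondary C6 alcohol with a group that survives the organolithium, amine and mild acid steps and is removed only when the butenolide is to close.

Step 10
Reactants: 15; 8
Product: 17 tert-butyl (3R,7S,9R)-9-[(tert-butyldimethylsilyl)oxy]-3,7-dimethyl-4-oxo-3-[(trimethylsilyl)oxy]-10-(trityloxy)dec-5-ynoate, via lithium acetylide 16 (not isolated)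
Conditions: n-BuLi, THF, −78 °C; then 8, −78 to −20 °C; aq. NH4Cl
Reagents that add atoms: none
Why: Acetylide addition to the N-methoxy-N-methylamide (Weinreb ketone synthesis) forms C1–C2, and the chelated tetrahedral adduct should persist until the quench so that only the ynone results.

Step 11
Reactants: 17
Product: 20 tert-butyl 2-[(2R)-5-{(2S,4R)-4-[(tert-butyldimethylsilyl)oxy]-5-hydroxypentan-2-yl}-2-methyl-3-oxo-2,3-dihydrofuran-2-yl]acetate, via diethylamino enone 18 (not isolated), via trityl furanone 19 (not isolated)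
Conditions: Et2NH, EtOH, rt; evaporate; p-toluenesulfonic acid monohydrate (1.5 equiv), MeOH/CH2Cl2, 0 °C to rt
Reagents that add atoms: none
Why: Conjugate addition of the amine to the ynone, then acid-mediated loss of the trimethylsilyl group and 5-exo-trig addition–elimination of the tertiary hydroxyl at the iminium carbon C3 should give the 3(2H)-furanone, and the same acidic methanol should cleave the primary trityl ether faster than the secondary silyl ether.

Step 12
Reactants: 20
Product: 21 tert-butyl 2-[(2R)-5-{(2S,4R)-4-[(tert-butyldimethylsilyl)oxy]-5-oxopentan-2-yl}-2-methyl-3-oxo-2,3-dihydrofuran-2-yl]acetate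
Conditions: Dess–Martin periodinane, CH2Cl2, 0 °C to rt
Reagents that add atoms: none
Why: Dess–Martin oxidation converts the primary alcohol into the α-silyloxy aldehyde under non-basic conditions that should not epimerise C6.

Step 13
Reactants: 21
Product: 22 methyl (2Z,4R,6S)-6-{(2R)-2-[2-(tert-butoxy)-2-oxoethyl]-2-methyl-3-oxo-2,3-dihydrofuran-5-yl}-4-[(tert-butyldimethylsilyl)oxy]-2-methylhept-2-enoate
Conditions: methyl 2-[bis(2,2,2-trifluoroethoxy)phosphoryl]propanoate, KN(SiMe3)2, 18-crown-6, THF, −78 °C; then 21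
Reagents that add atoms: methyl 2-[bis(2,2,2-trifluoroethoxy)phosphoryl]propanoate, COC(=O)C(C)P(=O)(OCC(F)(F)F)OCC(F)(F)F
Why: Still–Gennari olefination with the preformed phosphonate anion should give the Z trisubstituted enoate, which places the ester cis to C6 as lactonisation requires and brings in C11, C12 and C13.

Step 14
Reactants: 22
Product: 25 2-[(2R)-2-methyl-5-{(2S)-1-[(2R)-4-methyl-5-oxo-2,5-dihydrofuran-2-yl]propan-2-yl}-3-oxo-2,3-dihydrofuran-2-yl]acetic acid, via hydroxy enoate 23 (not isolated), via butenolide tert-butyl ester 24 (not isolated)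
Conditions: CF3CO2H/H2O (9:1), 0 °C to rt
Reagents that add atoms: none
Why: Acidolysis in which the silyl ether is cleaved, the (Z)-γ-hydroxy enoate lactonises to the α-methylbutenolide and the tert-butyl ester is cleaved, all under conditions that should leave the furanone and C6 untouched.

Step 15
Reactants: 25
Product: 26 Se-phenyl 2-[(2R)-2-methyl-5-{(2S)-1-[(2R)-4-methyl-5-oxo-2,5-dihydrofuran-2-yl]propan-2-yl}-3-oxo-2,3-dihydrofuran-2-yl]ethaneselenoate
Conditions: N-(phenylseleno)phthalimide, n-Bu3P, CH2Cl2, −30 to 0 °C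
Reagents that add atoms: N-(phenylseleno)phthalimide, O=C1N([Se]c2ccccc2)C(=O)c2ccccc12
Why: Redox condensation in which phosphine and selenium reagent turn the acid into an acyloxyphosphonium salt that phenylselenolate captures, under neutral conditions that the butenolide and the β-oxygenated acyl group should tolerate.

Step 16
Reactants: 26
Product: 27 (4S,6R,7S,10R,11R)-3,10-epoxy-1,8-dioxogermacr-2-en-12,6-olide (tricyclic C8 ketone, C11 methyl cis to C8)
Conditions: (Me3Si)3SiH, 2,2′-azobis(2-methylpropionitrile), benzene, 80 °C, syringe-pump addition to a 2 mM solution of 26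
Reagents that add atoms: none
Why: Proposed new method: tris(trimethylsilyl)silyl radicals abstract the phenylselenyl group of 26, the resulting C8 acyl radical (a nucleophilic σ-radical) adds to C7, the β-carbon of the α-methylbutenolide, and the tertiary C11 lactone radical is quenched by hydrogen transfer from the silane, whose silyl radical carries the chain. The closest known reactions are acyl radical macrocyclisations of phenyl selenoesters onto enones and acrylates in larger rings, ten-membered endo closures of alkyl radicals onto enones, and intermolecular radical additions to γ-substituted butenolides; an exo closure of this size onto a butenolide has not been described. The carbocycle closes in a 10-exo-trig mode (nine atoms if the path through the furanone oxygen is counted), helped by the planar furanone that already links C3 and C10 and leaves only the C4–C9 chain to fold. C7 is set by attack on the butenolide face anti to the C5 substituent at C6, which gives the 6,7-trans ring fusion, and C11 by hydrogen transfer anti to the new C7–C8 bond, which is expected to leave the methyl cis to C8 (11R) for correction in step 17. The closure must outrun loss of CO, direct reduction of the acyl radical and attack on the furanone: the acyl radical sits on a primary carbon and should decarbonylate slowly, slow addition keeps the silane concentration low, and the unhindered, electron-poor β-CH of the butenolide is matched to the radical, whereas C3 of the furanone is fully substituted, carries a donor oxygen and would lead to a strained 7-oxabicyclo[2.2.1]heptane.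

Step 17
Reactants: 27
Product: 28 (4S,6R,7S,10R,11S)-3,10-epoxy-1,8-dioxogermacr-2-en-12,6-olide (all-trans lactone)
Conditions: 1,8-diazabicyclo[5.4.0]undec-7-ene (0.3 equiv), toluene, 50 °C
Reagents that add atoms: none
Why: Base-mediated epimerisation through the enolates of the C8 ketone (C7) and of the lactone (C11) should converge on the lactone with C5, C8 and the C11 methyl mutually trans, the thermodynamic arrangement of trans-fused dihydro lactones of this class, so C11 is set here.

Step 18
Reactants: 28
Product: 29 (4S,6R,7R,8R,10R,11S)-3,10-epoxy-8-hydroxy-1-oxogermacr-2-en-12,6-olide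
Conditions: NaBH4, MeOH/CH2Cl2, −78 to −40 °C; AcOH quench
Reagents that add atoms: none
Why: Chemoselective borohydride reduction of the saturated ketone (the furanone carbonyl is a vinylogous ester and the lactone is inert), with hydride expected on the face of H7, away from the C7–C11 bond and the C10 methyl, to give the 8R alcohol.

Step 19
Reactants: 29; 30 tiglic acid
Product: 31 (4S,6R,7S,8S,10R,11S)-3,10-epoxy-8-[(E)-2-methylbut-2-enoyloxy]-1-oxogermacr-2-en-12,6-olide (target)
Conditions: Ph3P, diisopropyl azodicarboxylate, toluene, 0 °C to rt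
Reagents that add atoms: none
Why: Mitsunobu esterification in which the tiglate anion displaces the alkoxyphosphonium group at C8 with inversion, turning the 8R alcohol into the 8S ester without touching the alkene geometry of the acid.

Compound list
1 | (S)-lactic acid | C[C@H](O)C(=O)O | starting material
2 | pivalaldehyde | CC(C)(C)C=O | starting material
3 | (2S,5S)-2-tert-butyl-5-methyl-1,3-dioxolan-4-one | C[C@@H]1O[C@H](C(C)(C)C)OC1=O | intermediate
4 | tert-butyl bromoacetate | CC(C)(C)OC(=O)CBr | starting material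
5 | lithium (2S)-2-tert-butyl-5-methyl-1,3-dioxol-4-olate (enolate of 3) | CC1=C(O[Li])O[C@@H](C(C)(C)C)O1 | intermediate
6 | tert-butyl 2-[(2S,4R)-2-tert-butyl-4-methyl-5-oxo-1,3-dioxolan-4-yl]acetate | CC(C)(C)OC(=O)C[C@@]1(C)O[C@H](C(C)(C)C)OC1=O | intermediate
7 | tert-butyl (3R)-3-hydroxy-4-[methoxy(methyl)amino]-3-methyl-4-oxobutanoate | CC(C)(C)OC(=O)C[C@@](C)(O)C(=O)N(C)OC | intermediate
8 | tert-butyl (3R)-4-[methoxy(methyl)amino]-3-methyl-4-oxo-3-[(trimethylsilyl)oxy]butanoate | CC(C)(C)OC(=O)C[C@@](C)(O[Si](C)(C)C)C(=O)N(C)OC | intermediate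
9 | (5R)-5-(hydroxymethyl)dihydrofuran-2(3H)-one | O=C1CC[C@H](CO)O1 | starting material
10 | (5R)-5-[(trityloxy)methyl]dihydrofuran-2(3H)-one | O=C1CC[C@H](COC(c2ccccc2)(c2ccccc2)c2ccccc2)O1 | intermediate
11 | lithium (5R)-5-[(trityloxy)methyl]-4,5-dihydrofuran-2-olate (enolate of 10) | [Li]OC1=CC[C@H](COC(c2ccccc2)(c2ccccc2)c2ccccc2)O1 | intermediate
12 | (3S,5R)-3-methyl-5-[(trityloxy)methyl]dihydrofuran-2(3H)-one | O=C1[C@@H](C)C[C@H](COC(c2ccccc2)(c2ccccc2)c2ccccc2)O1 | intermediate
13 | (3S,5R)-3-methyl-5-[(trityloxy)methyl]tetrahydrofuran-2-ol, mixture of anomers | OC1[C@@H](C)C[C@H](COC(c2ccccc2)(c2ccccc2)c2ccccc2)O1 | intermediate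
14 | (2R,4S)-4-methyl-1-(trityloxy)hex-5-yn-2-ol | C#C[C@@H](C)C[C@@H](O)COC(c1ccccc1)(c1ccccc1)c1ccccc1 | intermediate
15 | tert-butyl(dimethyl){[(2R,4S)-4-methyl-1-(trityloxy)hex-5-yn-2-yl]oxy}silane | C#C[C@@H](C)C[C@@H](O[Si](C)(C)C(C)(C)C)COC(c1ccccc1)(c1ccccc1)c1ccccc1 | intermediate
16 | {(3S,5R)-5-[(tert-butyldimethylsilyl)oxy]-3-methyl-6-(trityloxy)hex-1-yn-1-yl}lithium (acetylide of 15) | [Li]C#C[C@@H](C)C[C@@H](O[Si](C)(C)C(C)(C)C)COC(c1ccccc1)(c1ccccc1)c1ccccc1 | intermediate
17 | tert-butyl (3R,7S,9R)-9-[(tert-butyldimethylsilyl)oxy]-3,7-dimethyl-4-oxo-3-[(trimethylsilyl)oxy]-10-(trityloxy)dec-5-ynoate | CC(C)(C)OC(=O)C[C@@](C)(O[Si](C)(C)C)C(=O)C#C[C@@H](C)C[C@@H](O[Si](C)(C)C(C)(C)C)COC(c1ccccc1)(c1ccccc1)c1ccccc1 | intermediate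
18 | tert-butyl (3R,5E,7S,9R)-9-[(tert-butyldimethylsilyl)oxy]-6-(diethylamino)-3,7-dimethyl-4-oxo-3-[(trimethylsilyl)oxy]-10-(trityloxy)dec-5-enoate | CC(C)(C)OC(=O)C[C@@](C)(O[Si](C)(C)C)C(=O)/C=C(\[C@@H](C)C[C@@H](O[Si](C)(C)C(C)(C)C)COC(c1ccccc1)(c1ccccc1)c1ccccc1)N(CC)CC | intermediate
19 | tert-butyl 2-[(2R)-5-{(2S,4R)-4-[(tert-butyldimethylsilyl)oxy]-5-(trityloxy)pentan-2-yl}-2-methyl-3-oxo-2,3-dihydrofuran-2-yl]acetate | CC(C)(C)OC(=O)C[C@@]1(C)OC(=CC1=O)[C@@H](C)C[C@@H](O[Si](C)(C)C(C)(C)C)COC(c1ccccc1)(c1ccccc1)c1ccccc1 | intermediate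
20 | tert-butyl 2-[(2R)-5-{(2S,4R)-4-[(tert-butyldimethylsilyl)oxy]-5-hydroxypentan-2-yl}-2-methyl-3-oxo-2,3-dihydrofuran-2-yl]acetate | CC(C)(C)OC(=O)C[C@@]1(C)OC(=CC1=O)[C@@H](C)C[C@@H](O[Si](C)(C)C(C)(C)C)CO | intermediate
21 | tert-butyl 2-[(2R)-5-{(2S,4R)-4-[(tert-butyldimethylsilyl)oxy]-5-oxopentan-2-yl}-2-methyl-3-oxo-2,3-dihydrofuran-2-yl]acetate | CC(C)(C)OC(=O)C[C@@]1(C)OC(=CC1=O)[C@@H](C)C[C@@H](O[Si](C)(C)C(C)(C)C)C=O | intermediate
22 | methyl (2Z,4R,6S)-6-{(2R)-2-[2-(tert-butoxy)-2-oxoethyl]-2-methyl-3-oxo-2,3-dihydrofuran-5-yl}-4-[(tert-butyldimethylsilyl)oxy]-2-methylhept-2-enoate | CC(C)(C)OC(=O)C[C@@]1(C)OC(=CC1=O)[C@@H](C)C[C@@H](O[Si](C)(C)C(C)(C)C)/C=C(/C)C(=O)OC | intermediate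
23 | methyl (2Z,4R,6S)-6-{(2R)-2-[2-(tert-butoxy)-2-oxoethyl]-2-methyl-3-oxo-2,3-dihydrofuran-5-yl}-4-hydroxy-2-methylhept-2-enoate | CC(C)(C)OC(=O)C[C@@]1(C)OC(=CC1=O)[C@@H](C)C[C@@H](O)/C=C(/C)C(=O)OC | intermediate
24 | tert-butyl 2-[(2R)-2-methyl-5-{(2S)-1-[(2R)-4-methyl-5-oxo-2,5-dihydrofuran-2-yl]propan-2-yl}-3-oxo-2,3-dihydrofuran-2-yl]acetate | CC(C)(C)OC(=O)C[C@@]1(C)OC(=CC1=O)[C@@H](C)C[C@H]1OC(=O)C(C)=C1 | intermediate
25 | 2-[(2R)-2-methyl-5-{(2S)-1-[(2R)-4-methyl-5-oxo-2,5-dihydrofuran-2-yl]propan-2-yl}-3-oxo-2,3-dihydrofuran-2-yl]acetic acid | OC(=O)C[C@@]1(C)OC(=CC1=O)[C@@H](C)C[C@H]1OC(=O)C(C)=C1 | intermediate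
26 | Se-phenyl 2-[(2R)-2-methyl-5-{(2S)-1-[(2R)-4-methyl-5-oxo-2,5-dihydrofuran-2-yl]propan-2-yl}-3-oxo-2,3-dihydrofuran-2-yl]ethaneselenoate | O=C([Se]c1ccccc1)C[C@@]1(C)OC(=CC1=O)[C@@H](C)C[C@H]1OC(=O)C(C)=C1 | intermediate
27 | (4S,6R,7S,10R,11R)-3,10-epoxy-1,8-dioxogermacr-2-en-12,6-olide (C11 epimer of 28) | O=C1C[C@@]2(C)OC(=CC2=O)[C@@H](C)C[C@H]2OC(=O)[C@H](C)[C@H]12 | intermediate
28 | (4S,6R,7S,10R,11S)-3,10-epoxy-1,8-dioxogermacr-2-en-12,6-olide | O=C1C[C@@]2(C)OC(=CC2=O)[C@@H](C)C[C@H]2OC(=O)[C@@H](C)[C@H]12 | intermediate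
29 | (4S,6R,7R,8R,10R,11S)-3,10-epoxy-8-hydroxy-1-oxogermacr-2-en-12,6-olide (C7 geometry unchanged, descriptor changes by priority only) | O[C@@H]1C[C@@]2(C)OC(=CC2=O)[C@@H](C)C[C@H]2OC(=O)[C@@H](C)[C@H]12 | intermediate
30 | tiglic acid, (E)-2-methylbut-2-enoic acid | C/C=C(\C)C(=O)O | starting material
31 | (4S,6R,7S,8S,10R,11S)-3,10-epoxy-8-[(E)-2-methylbut-2-enoyloxy]-1-oxogermacr-2-en-12,6-olide | C/C=C(\C)C(=O)O[C@H]1C[C@@]2(C)OC(=CC2=O)[C@@H](C)C[C@H]2OC(=O)[C@@H](C)[C@H]12 | target

Total step count: 19. Longest linear sequence: 15 steps (9 to 31, steps 5 to 19); the lactic acid branch (steps 1 to 4) joins at step 10.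

Steps most likely to fail

1. Step 16. What may go wrong: the acyl radical may be reduced by the silane, lose CO, or add to C3 of the furanone in a 5-exo mode before the strained ten-membered transition state is reached, and intermolecular addition may compete even at high dilution. Fallback: the ring is closed at the aldehyde oxidation level by a reductive ketyl–olefin coupling instead of an acyl radical chain. It sets out from acid 25. BH3·SMe2 in THF at 0 °C should reduce the carboxylic acid selectively to the 2-hydroxyethyl furanone F1, and Dess–Martin oxidation should give the C8 aldehyde F2. SmI2 (divalent samarium) in THF with t-BuOH at high dilution turns the aldehyde into its ketyl, which adds to C7 of the butenolide anti to C5; this reductive aldehyde–enoate coupling is in routine use for lactone and medium-ring synthesis. Protonation of the samarium enolate should give the tricyclic C8 carbinol F3 as a mixture at C8, and Dess–Martin oxidation of F3 comes back to the route at ketone 27.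

2. Step 17. What may go wrong: enolisation of the C8 ketone toward C9 can expel the furanone oxygen from C10 (retro-oxa-Michael ring opening, with possible loss of the C10 configuration on re-closure), enolisation toward C7 can eliminate the lactone carboxylate from C6, and exchange at the less acidic C11 may be slower than either. Fallback: the equilibration is moved to the end, where no ketone flanks C7 or C9. It sets out from ketone 27. Borohydride reduction as in step 18 should give the 11-epi alcohol F4, and Mitsunobu esterification with 30 as in step 19 the 11-epi tiglate F5. Treatment of F5 with 1,8-diazabicyclo[5.4.0]undec-7-ene in toluene at 80 °C should then epimerise only the lactone α-carbon C11 and comes back to the route at target 31.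

3. Step 19. What may go wrong: the alkoxyphosphonium ion at the hindered C8 may eliminate toward C9 or fail to react with the weakly acidic tiglic acid, and the plan also fails if the hydride in step 18 attacks the other face. Fallback: C8 is set by reagent control and acylated with retention. It sets out from ketone 28. Corey–Bakshi–Shibata reduction with catecholborane and (R)-1-methyl-3,3-diphenyltetrahydro-1H,3H-pyrrolo[1,2-c][1,3,2]oxazaborole, chosen to deliver hydride to the face opposite to that used by borohydride, should give the 8S alcohol F6. Yamaguchi esterification of F6 with 30 (2,4,6-trichlorobenzoyl chloride, Et3N, 4-(dimethylamino)pyridine, toluene) proceeds without change at C8 and comes back to the route at target 31.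

Further compounds
F1 | step 16 | (5R)-3-methyl-5-{(2S)-2-[(5R)-5-(2-hydroxyethyl)-5-methyl-4-oxo-4,5-dihydrofuran-2-yl]propyl}furan-2(5H)-one | OCC[C@@]1(C)OC(=CC1=O)[C@@H](C)C[C@H]1OC(=O)C(C)=C1
F2 | step 16 | 2-[(2R)-2-methyl-5-{(2S)-1-[(2R)-4-methyl-5-oxo-2,5-dihydrofuran-2-yl]propan-2-yl}-3-oxo-2,3-dihydrofuran-2-yl]acetaldehyde | O=CC[C@@]1(C)OC(=CC1=O)[C@@H](C)C[C@H]1OC(=O)C(C)=C1
F3 | step 16 | (4S,6R,10R,11R)-3,10-epoxy-8-hydroxy-1-oxogermacr-2-en-12,6-olide, C7 as in 27, both C8 epimers | OC1C[C@@]2(C)OC(=CC2=O)[C@@H](C)C[C@H]2OC(=O)[C@H](C)[C@H]12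
F4 | step 17 | (4S,6R,7R,8R,10R,11R)-3,10-epoxy-8-hydroxy-1-oxogermacr-2-en-12,6-olide | O[C@@H]1C[C@@]2(C)OC(=CC2=O)[C@@H](C)C[C@H]2OC(=O)[C@H](C)[C@H]12
F5 | step 17 | (4S,6R,7S,8S,10R,11R)-3,10-epoxy-8-[(E)-2-methylbut-2-enoyloxy]-1-oxogermacr-2-en-12,6-olide (C11 epimer of 31) | C/C=C(\C)C(=O)O[C@H]1C[C@@]2(C)OC(=CC2=O)[C@@H](C)C[C@H]2OC(=O)[C@H](C)[C@H]12
F6 | step 19 | (4S,6R,7R,8S,10R,11S)-3,10-epoxy-8-hydroxy-1-oxogermacr-2-en-12,6-olide | O[C@H]1C[C@@]2(C)OC(=CC2=O)[C@@H](C)C[C@H]2OC(=O)[C@@H](C)[C@H]12
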